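**Plan**

- Retrosynthesis: the N–CH3 group (from a methyl carbamate) and the O–CH3 bond at C8 are cut first. The isoquinoline benzene ring is then opened at C5–C6, C7–C8 and C8–C8a, with C4a–C5 traced back to a Wolff shift, giving an alkenyl aryl diazo ketone and methoxyethyne. The diazo ketone is cut at CH2–C(O) (Weinreb amide plus naphthylmethyl Grignard reagent) and at C4a–C(O) (carbonylation of an enol triflate).
- Enabling feature (isoquinoline locants, primed for the naphthalene): the benzene ring C4a/C5/C6/C7/C8/C8a has oxygen on C6 and C8 (meta) and the naphthalene carbon C8' on C5. This is the pattern a vinylketene/ynol ether benzannulation delivers. The ring is fused to a cis-2,6-dimethylpiperidine unit (C1–N2–C3) that has a mirror plane as long as the benzene ring is missing.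
- Forward order: the naphthalene is built first (Stobbe condensation and Friedel–Crafts closure on a bromine-blocked benzaldehyde). The piperidine ring comes from 4-methoxypyridine by two methyl additions. The two fragments are joined as a ketone, and the benzene ring of the isoquinoline is closed third from last.
- Stereochemistry: the cis relation of C1 and C3 comes from an axial conjugate addition that gives a meso piperidone. The absolute configuration comes from desymmetrising this ketone with a chiral lithium amide. Neither centre is touched afterwards.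

Key step: step 15

Assumption: the target SMILES fixes C1 and C3 only; the hindered C5–C8' axis is undefined, so the biaryl compounds from step 15 on are taken as mixtures of the two rotational isomers and no control is claimed.
Assumption: the (R,R)-amide is written in step 10; which antipode removes the proton next to the (R)-carbon must be settled by experiment, and the (S,S)-amine is equally available.
Remark: the oxygen substituent of the ynol ether is a spectator in the key step, so methyl is used because it is what O6 carries in the target.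

Step 1
Reactants: 1 2-bromo-5-methoxybenzaldehyde; 2 diethyl succinate
Product: 3 (E)-4-(2-bromo-5-methoxyphenyl)-3-(ethoxycarbonyl)but-3-enoic acid
Conditions: NaOEt, EtOH, reflux; then aq HCl
Reagents that add atoms: none
Why: Stobbe condensation, in which the succinate enolate adds to the non-enolisable aldehyde, the alkoxide lactonises and E1cB opening of the lactone gives the alkylidene succinic half-ester, mainly with the aryl group cis to the CH2CO2H arm as the ring closure needs.

Step 2
Reactants: 3 (E)-4-(2-bromo-5-methoxyphenyl)-3-(ethoxycarbonyl)but-3-enoic acid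
Product: 6 ethyl 4-acetoxy-8-bromo-5-methoxynaphthalene-2-carboxylate, via mixed anhydride 4 (not isolated), via naphthol 5 (not isolated)
Conditions: Ac2O, NaOAc, 140 °C
Reagents that add atoms: acetic anhydride CC(=O)OC(C)=O
Why: Intramolecular Friedel–Crafts acylation through the mixed anhydride can only occur at the ring carbon ortho to the methoxy group because the other ortho position carries bromine, and the naphthol formed is acetylated in the same pot.

Step 3
Reactants: 6 ethyl 4-acetoxy-8-bromo-5-methoxynaphthalene-2-carboxylate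
Product: 8 ethyl 8-bromo-4,5-dimethoxynaphthalene-2-carboxylate, via sodium naphtholate 7 (not isolated)
Conditions: NaOEt (1 equiv), EtOH, 0 °C → rt; then MeI, DMF, rt
Reagents that add atoms: iodomethane CI
Why: Ethoxide cleaves the aryl acetate by transesterification without changing the ethyl ester, and the naphtholate is O-methylated by iodomethane in a Williamson ether synthesis.

Step 4
Reactants: 8 ethyl 8-bromo-4,5-dimethoxynaphthalene-2-carboxylate
Product: 9 (8-bromo-4,5-dimethoxynaphthalen-2-yl)methanol
Conditions: LiAlH4, THF, 0 °C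
Reagents that add atoms: none
Why: Hydride reduction of the ester to the primary alcohol at 0 °C, conditions under which the aryl bromide and the aryl methyl ethers are inert.

Step 5
Reactants: 9 (8-bromo-4,5-dimethoxynaphthalen-2-yl)methanol
Product: 11 1-bromo-4,5-dimethoxy-7-methylnaphthalene, via mesylate 10 (not isolated)
Conditions: MsCl, Et3N, THF, 0 °C; then LiEt3BH, 0 °C → rt
Reagents that add atoms: none
Why: The benzylic alcohol is activated as its mesylate and the sulfonate is displaced by hydride from LiEt3BH in an SN2 reaction, a standard two-stage deoxygenation that leaves the aryl bromide untouched.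

Step 6
Reactants: 11 1-bromo-4,5-dimethoxy-7-methylnaphthalene
Product: 13 (4,5-dimethoxy-7-methylnaphthalen-1-yl)methanol, via aryllithium 12 (not isolated)
Conditions: n-BuLi, THF, −78 °C; then (CH2O)n, −78 °C → rt; aq NH4Cl
Reagents that add atoms: formaldehyde (as paraformaldehyde) C=O
Why: Bromine–lithium exchange is fast at −78 °C and the aryllithium adds to monomeric formaldehyde released from paraformaldehyde to give the benzylic alcohol.

Step 7
Reactants: 13 (4,5-dimethoxy-7-methylnaphthalen-1-yl)methanol
Product: 14 1-(chloromethyl)-4,5-dimethoxy-7-methylnaphthalene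
Conditions: SOCl2, pyridine, CH2Cl2, 0 °C; used at once
Reagents that add atoms: thionyl chloride ClS(Cl)=O
Why: Chlorodehydroxylation through the chlorosulfite, with pyridine as acid scavenger, is easy at this benzylic position, which is activated by the para methoxy group.

Step 8
Reactants: 15 4-methoxypyridine
Product: 18 methyl 2-methyl-4-oxo-2,3-dihydropyridine-1(2H)-carboxylate (racemic), via acylpyridinium chloride 16 (not isolated), via dihydropyridine enol ether 17 (not isolated)
Conditions: ClCO2Me, THF, −40 °C; MeMgBr, −78 °C; then 1 M aq HCl, rt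
Reagents that add atoms: methyl chloroformate COC(Cl)=O; methylmagnesium bromide C[Mg]Br; water O
Why: Grignard addition to an N-acylpyridinium salt occurs at C2 because C4 is blocked by the methoxy group, and acid hydrolysis of the enol ether gives the dihydropyridone, whose new stereocentre is racemic, which is of no consequence because the next step leads to a meso compound.

Step 9
Reactants: 18 methyl 2-methyl-4-oxo-2,3-dihydropyridine-1(2H)-carboxylate (racemic)
Product: 20 methyl (2R,6S)-2,6-dimethyl-4-oxopiperidine-1-carboxylate (cis, meso), via silyl enol ether 19 (not isolated)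
Conditions: MeMgBr, CuBr·SMe2 (10 mol%), TMSCl, THF, −78 °C; then 1 M aq HCl, 0 °C
Reagents that add atoms: methylmagnesium bromide C[Mg]Br
Why: Copper-catalysed conjugate addition of the Grignard reagent, accelerated by TMSCl, proceeds by axial attack on the half-chair in which the 2-methyl group is axial to avoid allylic strain with the carbamate, so the new methyl group enters cis and the ketone obtained after hydrolysis of the silyl enol ether is meso.

Step 10
Reactants: 20 methyl (2R,6S)-2,6-dimethyl-4-oxopiperidine-1-carboxylate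
Product: 22 methyl (2S,6R)-2,6-dimethyl-4-(trifluoromethylsulfonyloxy)-3,6-dihydro-2H-pyridine-1-carboxylate, via lithium enolate 21 (not isolated)
Conditions: (R,R)-bis(1-phenylethyl)amine, n-BuLi, LiCl, THF, −78 °C; 20; then 5-Cl-2-pyridyl-NTf2, −78 → −20 °C
Reagents that add atoms: N-(5-chloropyridin-2-yl)-bis(trifluoromethanesulfonyl)imide FC(F)(F)S(=O)(=O)N(c1ccc(Cl)cn1)S(=O)(=O)C(F)(F)F
Why: Enantioselective deprotonation of a meso ketone by a C2-symmetric chiral lithium amide (desymmetrisation) distinguishes the two enantiotopic CH2 groups, and O-sulfonylation of the enolate fixes the double bond on the side of the (R)-configured carbon, so that no new stereocentre is made but the two existing ones become the (6R) and (2S) centres of one enantiomer.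

Step 11
Reactants: 22 methyl (2S,6R)-2,6-dimethyl-4-(trifluoromethylsulfonyloxy)-3,6-dihydro-2H-pyridine-1-carboxylate
Product: 23 methyl (2S,6R)-4-[methoxy(methyl)carbamoyl]-2,6-dimethyl-3,6-dihydro-2H-pyridine-1-carboxylate
Conditions: Pd(OAc)2 (5 mol%), Xantphos, CO (1 atm), MeNHOMe·HCl, Et3N, DMF, 50 °C
Reagents that add atoms: carbon monoxide [C-]#[O+]; N,O-dimethylhydroxylamine hydrochloride CNOC.Cl
Why: Palladium-catalysed aminocarbonylation, in which oxidative addition of zerovalent palladium to the alkenyl triflate, CO insertion and attack of the hydroxylamine on the acylpalladium species give the Weinreb amide without touching the allylic stereocentre.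

Step 12
Reactants: 14 1-(chloromethyl)-4,5-dimethoxy-7-methylnaphthalene; 23 methyl (2S,6R)-4-[methoxy(methyl)carbamoyl]-2,6-dimethyl-3,6-dihydro-2H-pyridine-1-carboxylate
Product: 25 methyl (2S,6R)-4-[2-(4,5-dimethoxy-7-methylnaphthalen-1-yl)acetyl]-2,6-dimethyl-3,6-dihydro-2H-pyridine-1-carboxylate, via Grignard reagent 24 (not isolated)
Conditions: 14, Mg turnings, THF, 0 °C (slow addition, dilute); then 23, −20 → 0 °C; aq NH4Cl
Reagents that add atoms: none
Why: Weinreb ketone synthesis, in which the benzylic Grignard reagent adds once to the amide carbonyl and the magnesium-chelated tetrahedral adduct survives until work-up, which excludes a second addition and conjugate addition to the enone.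

Step 13
Reactants: 25 methyl (2S,6R)-4-[2-(4,5-dimethoxy-7-methylnaphthalen-1-yl)acetyl]-2,6-dimethyl-3,6-dihydro-2H-pyridine-1-carboxylate
Product: 26 methyl (2S,6R)-4-[2-diazo-2-(4,5-dimethoxy-7-methylnaphthalen-1-yl)acetyl]-2,6-dimethyl-3,6-dihydro-2H-pyridine-1-carboxylate
Conditions: 4-acetamidobenzenesulfonyl azide, DBU, MeCN, 0 °C → rt
Reagents that add atoms: 4-acetamidobenzenesulfonyl azide CC(=O)Nc1ccc(cc1)S(=O)(=O)N=[N+]=[N-]
Why: Regitz diazo transfer, in which the CH2 group flanked by the carbonyl and the naphthyl ring is by far the most acidic site, so DBU forms this enolate selectively and the sulfonyl azide delivers the diazo group to it.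

Step 14
Reactants: 27 2-chloro-1,1-dimethoxyethane
Product: 29 methoxyethyne, via sodium methoxyethynide 28 (not isolated)
Conditions: NaNH2 (3 equiv), liquid NH3, −33 °C; then saturated aq NaCl, −70 °C; distilled (bp about 23 °C) into cold ClCH2CH2Cl
Reagents that add atoms: none
Why: Twofold base-induced elimination (HCl, then methanol) from the chloroacetal with NaNH2 gives the sodium acetylide of the ynol ether, which is protonated on aqueous quench, the classical route to alkoxyethynes.

Step 15
Reactants: 26 methyl (2S,6R)-4-[2-diazo-2-(4,5-dimethoxy-7-methylnaphthalen-1-yl)acetyl]-2,6-dimethyl-3,6-dihydro-2H-pyridine-1-carboxylate; 29 methoxyethyne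
Product: 34 methyl (1R,3S)-5-(4,5-dimethoxy-7-methylnaphthalen-1-yl)-8-hydroxy-6-methoxy-1,3-dimethyl-3,4-dihydro-1H-isoquinoline-2-carboxylate, via ketene 30 (not isolated), via cyclobutenone 31 (not isolated), via dienylketene 32 (not isolated), via cyclohexadienone 33 (not isolated)
Conditions: 29 (5 equiv), ClCH2CH2Cl, hν (450 nm LEDs), rt, sealed tube; then 80 °C
Reagents that add atoms: none
Why: Excitation of the aryl diazo ketone expels N2 and the alkenyl carbon C4a shifts from the acyl carbon (future C8) to the diazo carbon C5 (photochemical Wolff rearrangement), giving aryl(alkenyl)ketene 30, a vinylketene of the kind on which the Danheiser benzannulation rests, which is the closest known reaction type. The nucleophilic CH terminus of ynol ether 29 bonds to the ketene carbonyl carbon, so a [2+2] cycloaddition closes the transient four-membered ring of 31 with C7–C8 and C5–C6 formed, the methoxy group on C6 and C7 left unsubstituted. At 80 °C conrotatory four-electron opening of 31 gives dienylketene 32, and disrotatory six-electron electrocyclisation onto the ring alkene (C8–C8a) closes the benzene ring as dienone 33, which tautomerises to phenol 34. No new stereocentre survives: the quaternary carbon of 31 and C8a of 33 are erased on aromatisation, C1 and C3 pass through untouched because neither C–H bond takes part, and the C5–C8' axis forms without control. The step needs closure at C8a and not at the naphthalene ortho carbon C7', and this is secured because the dienylketene isomer that holds the naphthyl group next to the ketene could cyclise only by breaking naphthalene aromaticity and therefore reverts to 31, whereas the isomer that holds the ring alkene there cyclises readily.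

Step 16
Reactants: 34 methyl (1R,3S)-5-(4,5-dimethoxy-7-methylnaphthalen-1-yl)-8-hydroxy-6-methoxy-1,3-dimethyl-3,4-dihydro-1H-isoquinoline-2-carboxylate
Product: 35 methyl (1R,3S)-5-(4,5-dimethoxy-7-methylnaphthalen-1-yl)-6,8-dimethoxy-1,3-dimethyl-3,4-dihydro-1H-isoquinoline-2-carboxylate
Conditions: MeI, K2CO3, DMF, rt
Reagents that add atoms: iodomethane CI
Why: Williamson methylation of the remaining phenol, in which only oxygen is alkylated because the carbamate nitrogen bears no hydrogen and the benzylic C1–H is not acidic under carbonate conditions.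

Step 17
Reactants: 35 methyl (1R,3S)-5-(4,5-dimethoxy-7-methylnaphthalen-1-yl)-6,8-dimethoxy-1,3-dimethyl-3,4-dihydro-1H-isoquinoline-2-carboxylate
Product: 36 (1R,3S)-5-(4,5-dimethoxy-7-methylnaphthalen-1-yl)-6,8-dimethoxy-1,2,3-trimethyl-1,2,3,4-tetrahydroisoquinoline
Conditions: LiAlH4, THF, reflux
Reagents that add atoms: none
Why: LiAlH4 reduces the methyl carbamate through the hemiaminal and iminium stage to the N-methyl group, a standard carbamate to N-methyl conversion that does not affect C1, C3 or the aryl ethers.

**Compound list**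

1 | 2-bromo-5-methoxybenzaldehyde | COc1ccc(Br)c(C=O)c1 | starting material
2 | diethyl succinate | CCOC(=O)CCC(=O)OCC | starting material
3 | (E)-4-(2-bromo-5-methoxyphenyl)-3-(ethoxycarbonyl)but-3-enoic acid | CCOC(=O)/C(CC(O)=O)=C/c1cc(OC)ccc1Br | intermediate
4 | acetic (E)-4-(2-bromo-5-methoxyphenyl)-3-(ethoxycarbonyl)but-3-enoic anhydride (mixed anhydride, not isolated) | CCOC(=O)/C(CC(=O)OC(C)=O)=C/c1cc(OC)ccc1Br | intermediate
5 | ethyl 8-bromo-4-hydroxy-5-methoxynaphthalene-2-carboxylate (naphthol, not isolated) | CCOC(=O)c1cc(O)c2c(OC)ccc(Br)c2c1 | intermediate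
6 | ethyl 4-acetoxy-8-bromo-5-methoxynaphthalene-2-carboxylate | CCOC(=O)c1cc(OC(C)=O)c2c(OC)ccc(Br)c2c1 | intermediate
7 | sodium 5-bromo-3-(ethoxycarbonyl)-8-methoxynaphthalen-1-olate (not isolated) | CCOC(=O)c1cc([O-])c2c(OC)ccc(Br)c2c1.[Na+] | intermediate
8 | ethyl 8-bromo-4,5-dimethoxynaphthalene-2-carboxylate | CCOC(=O)c1cc(OC)c2c(OC)ccc(Br)c2c1 | intermediate
9 | (8-bromo-4,5-dimethoxynaphthalen-2-yl)methanol | OCc1cc(OC)c2c(OC)ccc(Br)c2c1 | intermediate
10 | (8-bromo-4,5-dimethoxynaphthalen-2-yl)methyl methanesulfonate (not isolated) | CS(=O)(=O)OCc1cc(OC)c2c(OC)ccc(Br)c2c1 | intermediate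
11 | 1-bromo-4,5-dimethoxy-7-methylnaphthalene | Cc1cc(OC)c2c(OC)ccc(Br)c2c1 | intermediate
12 | (4,5-dimethoxy-7-methylnaphthalen-1-yl)lithium (not isolated) | [Li]c1ccc(OC)c2c(OC)cc(C)cc12 | intermediate
13 | (4,5-dimethoxy-7-methylnaphthalen-1-yl)methanol | OCc1ccc(OC)c2c(OC)cc(C)cc12 | intermediate
14 | 1-(chloromethyl)-4,5-dimethoxy-7-methylnaphthalene | ClCc1ccc(OC)c2c(OC)cc(C)cc12 | intermediate
15 | 4-methoxypyridine | COc1ccncc1 | starting material
16 | 4-methoxy-1-(methoxycarbonyl)pyridin-1-ium chloride (not isolated) | COC(=O)[n+]1ccc(OC)cc1.[Cl-] | intermediate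
17 | methyl 4-methoxy-2-methyl-2H-pyridine-1-carboxylate, racemic (not isolated) | COC(=O)N1C=CC(OC)=CC1C | intermediate
18 | methyl 2-methyl-4-oxo-2,3-dihydropyridine-1(2H)-carboxylate, racemic | COC(=O)N1C=CC(=O)CC1C | intermediate
19 | methyl cis-2,6-dimethyl-4-(trimethylsiloxy)-3,6-dihydro-2H-pyridine-1-carboxylate, racemic, one enantiomer drawn (not isolated) | C[C@H]1N(C(=O)OC)[C@@H](C)CC(=C1)O[Si](C)(C)C | intermediate
20 | methyl (2R,6S)-2,6-dimethyl-4-oxopiperidine-1-carboxylate (cis, meso) | C[C@H]1N(C(=O)OC)[C@@H](C)CC(=O)C1 | intermediate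
21 | lithium (2S,6R)-1-(methoxycarbonyl)-2,6-dimethyl-1,2,3,6-tetrahydropyridin-4-olate (not isolated) | C[C@H]1N(C(=O)OC)[C@@H](C)CC(=C1)[O-].[Li+] | intermediate
22 | methyl (2S,6R)-2,6-dimethyl-4-(trifluoromethylsulfonyloxy)-3,6-dihydro-2H-pyridine-1-carboxylate | C[C@H]1N(C(=O)OC)[C@@H](C)CC(=C1)OS(=O)(=O)C(F)(F)F | intermediate
23 | methyl (2S,6R)-4-[methoxy(methyl)carbamoyl]-2,6-dimethyl-3,6-dihydro-2H-pyridine-1-carboxylate | C[C@H]1N(C(=O)OC)[C@@H](C)CC(=C1)C(=O)N(C)OC | intermediate
24 | [(4,5-dimethoxy-7-methylnaphthalen-1-yl)methyl]magnesium chloride (not isolated) | Cl[Mg]Cc1ccc(OC)c2c(OC)cc(C)cc12 | intermediate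
25 | methyl (2S,6R)-4-[2-(4,5-dimethoxy-7-methylnaphthalen-1-yl)acetyl]-2,6-dimethyl-3,6-dihydro-2H-pyridine-1-carboxylate | C[C@H]1N(C(=O)OC)[C@@H](C)CC(=C1)C(=O)Cc1ccc(OC)c2c(OC)cc(C)cc12 | intermediate
26 | methyl (2S,6R)-4-[2-diazo-2-(4,5-dimethoxy-7-methylnaphthalen-1-yl)acetyl]-2,6-dimethyl-3,6-dihydro-2H-pyridine-1-carboxylate | C[C@H]1N(C(=O)OC)[C@@H](C)CC(=C1)C(=O)C(=[N+]=[N-])c1ccc(OC)c2c(OC)cc(C)cc12 | intermediate
27 | 2-chloro-1,1-dimethoxyethane (chloroacetaldehyde dimethyl acetal) | COC(CCl)OC | starting material
28 | sodium methoxyethynide (not isolated) | [Na+].[C-]#COC | intermediate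
29 | methoxyethyne | COC#C | intermediate
30 | methyl (2S,6R)-4-[1-(4,5-dimethoxy-7-methylnaphthalen-1-yl)-2-oxoethenyl]-2,6-dimethyl-3,6-dihydro-2H-pyridine-1-carboxylate (ketene, not isolated) | C[C@H]1N(C(=O)OC)[C@@H](C)CC(=C1)C(=C=O)c1ccc(OC)c2c(OC)cc(C)cc12 | intermediate
31 | methyl (2S,6R)-4-[1-(4,5-dimethoxy-7-methylnaphthalen-1-yl)-2-methoxy-4-oxocyclobut-2-en-1-yl]-2,6-dimethyl-3,6-dihydro-2H-pyridine-1-carboxylate (cyclobutenone, ring carbon unassigned, not isolated) | C[C@H]1N(C(=O)OC)[C@@H](C)CC(=C1)C1(c2ccc(OC)c3c(OC)cc(C)cc23)C(=O)C=C1OC | intermediate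
32 | methyl (2S,6R)-4-[1-(4,5-dimethoxy-7-methylnaphthalen-1-yl)-2-methoxy-4-oxobuta-1,3-dienyl]-2,6-dimethyl-3,6-dihydro-2H-pyridine-1-carboxylate (dienylketene, ring alkene cis to the ketene arm, not isolated) | C[C@H]1N(C(=O)OC)[C@@H](C)CC(=C1)/C(c1ccc(OC)c2c(OC)cc(C)cc12)=C(\C=C=O)OC | intermediate
33 | methyl (1R,3S)-5-(4,5-dimethoxy-7-methylnaphthalen-1-yl)-6-methoxy-1,3-dimethyl-8-oxo-1,3,4,8a-tetrahydroisoquinoline-2(8H)-carboxylate (C8a unassigned, not isolated) | C[C@H]1N(C(=O)OC)[C@@H](C)CC2=C(c3ccc(OC)c4c(OC)cc(C)cc34)C(OC)=CC(=O)C12 | intermediate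
34 | methyl (1R,3S)-5-(4,5-dimethoxy-7-methylnaphthalen-1-yl)-8-hydroxy-6-methoxy-1,3-dimethyl-3,4-dihydro-1H-isoquinoline-2-carboxylate | C[C@H]1N(C(=O)OC)[C@@H](C)Cc2c(-c3ccc(OC)c4c(OC)cc(C)cc34)c(OC)cc(O)c21 | intermediate
35 | methyl (1R,3S)-5-(4,5-dimethoxy-7-methylnaphthalen-1-yl)-6,8-dimethoxy-1,3-dimethyl-3,4-dihydro-1H-isoquinoline-2-carboxylate | C[C@H]1N(C(=O)OC)[C@@H](C)Cc2c(-c3ccc(OC)c4c(OC)cc(C)cc34)c(OC)cc(OC)c21 | intermediate
36 | (1R,3S)-5-(4,5-dimethoxy-7-methylnaphthalen-1-yl)-6,8-dimethoxy-1,2,3-trimethyl-1,2,3,4-tetrahydroisoquinoline | COc1cc(OC)c2c(c1-c1ccc(OC)c3c(OC)cc(C)cc13)C[C@H](C)N(C)[C@@H]2C | target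

**Step count**

Total: 17 steps. Longest linear sequence: 12 steps (steps 1–7, 12, 13, 15, 16, 17).

**Steps most likely to fail**

1. Step 15. The doubly substituted, hindered ketene may be captured by the ynol ether too slowly and be lost to dimerisation or other pathways. The dienylketene may also close onto the naphthalene ortho carbon if ring opening of the cyclobutenone does not equilibrate.

   The fallback sets out from Weinreb amide 23 and bromide 11 and returns at 35. The benzene ring is built by the same benzannulation without the naphthyl group, in its most-used form with a diazomethyl ketone, and the biaryl bond is made afterwards by cross-coupling.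
   - MeMgBr should convert 23 into the methyl ketone methyl (2S,6R)-4-acetyl-2,6-dimethyl-3,6-dihydro-2H-pyridine-1-carboxylate F1.
   - LiN(SiMe3)2 and 2,2,2-trifluoroethyl trifluoroacetate give the trifluoroacetyl ketone methyl (2S,6R)-2,6-dimethyl-4-(4,4,4-trifluoro-3-oxobutanoyl)-3,6-dihydro-2H-pyridine-1-carboxylate F2.
   - MsN3, Et3N and water in MeCN effect detrifluoroacetylative diazo transfer to the diazomethyl ketone methyl (2S,6R)-4-(2-diazoacetyl)-2,6-dimethyl-3,6-dihydro-2H-pyridine-1-carboxylate F3.
   - Irradiation of F3 with 29 and heating should give the phenol methyl (1R,3S)-8-hydroxy-6-methoxy-1,3-dimethyl-3,4-dihydro-1H-isoquinoline-2-carboxylate F4.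
   - MeI and K2CO3 give the dimethyl ether methyl (1R,3S)-6,8-dimethoxy-1,3-dimethyl-3,4-dihydro-1H-isoquinoline-2-carboxylate F5.
   - NBS in MeCN should give the bromide methyl (1R,3S)-5-bromo-6,8-dimethoxy-1,3-dimethyl-3,4-dihydro-1H-isoquinoline-2-carboxylate F6, since C5 is para to the C8 methoxy group and less shielded than C7, which lies between two methoxy groups.
   - Bromide 11 is converted through aryllithium 12 and B(OMe)3 into (4,5-dimethoxy-7-methylnaphthalen-1-yl)boronic acid F7.
   - Suzuki–Miyaura coupling of F6 with F7 (Pd(OAc)2, SPhos, K3PO4, toluene/water, 100 °C) should give 35.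

2. Step 10. Discrimination of the enantiotopic CH2 groups may be incomplete or in the unwanted sense, because the carbamate forces both methyl groups axial and deprotonation may occur from a twist conformation. Proton exchange between enolate and ketone can erode the selectivity further. The enantiomeric purity would be checked at 22 or 23 and, if needed, raised by crystallisation of a later intermediate.

   The fallback sets out from 15 and returns at 22. The first stereocentre is set catalytically at the pyridinium stage, and the second methyl addition then delivers the enolate regiospecifically, so no desymmetrisation is needed.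
   - Acylpyridinium salt 16 is treated with MeMgBr in the presence of CuBr·SMe2 and a chiral bisphosphine such as Ph-BPE (the antipode that leads to the (S)-product), a catalytic enantioselective dearomatisation. This gives the enol ether methyl (S)-4-methoxy-2-methyl-2H-pyridine-1-carboxylate F8.
   - Acid hydrolysis gives methyl (S)-2-methyl-4-oxo-2,3-dihydropyridine-1(2H)-carboxylate F9.
   - Copper-catalysed addition of MeMgBr to F9, cis as in step 9, gives bromomagnesium (2S,6R)-1-(methoxycarbonyl)-2,6-dimethyl-1,2,3,6-tetrahydropyridin-4-olate F10, whose double bond already lies on the side of the new stereocentre.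
   - The chloropyridyl triflimide of step 10, added to the same flask, converts F10 into 22.

3. Step 12. Formation of the electron-rich naphthylmethyl Grignard reagent may be accompanied by Wurtz-type homocoupling, and the reagent may attack through the ring position next to the CH2 group and not through the benzylic carbon.

   The fallback sets out from 14 and 23 and returns at 25. A sulfone-stabilised carbanion replaces the Grignard reagent.
   - Chloride 14 and PhSO2Na in DMF give the sulfone 4,5-dimethoxy-7-methyl-1-(phenylsulfonylmethyl)naphthalene F11.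
   - n-BuLi in THF at −78 °C gives [(4,5-dimethoxy-7-methylnaphthalen-1-yl)(phenylsulfonyl)methyl]lithium F12.
   - F12 is acylated by 23 to the keto sulfone methyl (2S,6R)-4-[2-(4,5-dimethoxy-7-methylnaphthalen-1-yl)-2-(phenylsulfonyl)acetyl]-2,6-dimethyl-3,6-dihydro-2H-pyridine-1-carboxylate F13.
   - Reductive cleavage of the C–S bond with SmI2 in THF/MeOH at −78 °C should return ketone 25.

Further compounds
F1 | step 15 | methyl (2S,6R)-4-acetyl-2,6-dimethyl-3,6-dihydro-2H-pyridine-1-carboxylate | C[C@H]1N(C(=O)OC)[C@@H](C)CC(=C1)C(C)=O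
F2 | step 15 | methyl (2S,6R)-2,6-dimethyl-4-(4,4,4-trifluoro-3-oxobutanoyl)-3,6-dihydro-2H-pyridine-1-carboxylate | C[C@H]1N(C(=O)OC)[C@@H](C)CC(=C1)C(=O)CC(=O)C(F)(F)F
F3 | step 15 | methyl (2S,6R)-4-(2-diazoacetyl)-2,6-dimethyl-3,6-dihydro-2H-pyridine-1-carboxylate | C[C@H]1N(C(=O)OC)[C@@H](C)CC(=C1)C(=O)C=[N+]=[N-]
F4 | step 15 | methyl (1R,3S)-8-hydroxy-6-methoxy-1,3-dimethyl-3,4-dihydro-1H-isoquinoline-2-carboxylate | C[C@H]1N(C(=O)OC)[C@@H](C)Cc2cc(OC)cc(O)c21
F5 | step 15 | methyl (1R,3S)-6,8-dimethoxy-1,3-dimethyl-3,4-dihydro-1H-isoquinoline-2-carboxylate | C[C@H]1N(C(=O)OC)[C@@H](C)Cc2cc(OC)cc(OC)c21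
F6 | step 15 | methyl (1R,3S)-5-bromo-6,8-dimethoxy-1,3-dimethyl-3,4-dihydro-1H-isoquinoline-2-carboxylate | C[C@H]1N(C(=O)OC)[C@@H](C)Cc2c(Br)c(OC)cc(OC)c21
F7 | step 15 | (4,5-dimethoxy-7-methylnaphthalen-1-yl)boronic acid | OB(O)c1ccc(OC)c2c(OC)cc(C)cc12
F8 | step 10 | methyl (S)-4-methoxy-2-methyl-2H-pyridine-1-carboxylate | COC1=C[C@H](C)N(C(=O)OC)C=C1
F9 | step 10 | methyl (S)-2-methyl-4-oxo-2,3-dihydropyridine-1(2H)-carboxylate | O=C1C=CN(C(=O)OC)[C@@H](C)C1
F10 | step 10 | bromomagnesium (2S,6R)-1-(methoxycarbonyl)-2,6-dimethyl-1,2,3,6-tetrahydropyridin-4-olate | C[C@H]1N(C(=O)OC)[C@@H](C)CC(=C1)O[Mg]Br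
F11 | step 12 | 4,5-dimethoxy-7-methyl-1-(phenylsulfonylmethyl)naphthalene | O=S(=O)(Cc1ccc(OC)c2c(OC)cc(C)cc12)c1ccccc1
F12 | step 12 | [(4,5-dimethoxy-7-methylnaphthalen-1-yl)(phenylsulfonyl)methyl]lithium | [Li]C(c1ccc(OC)c2c(OC)cc(C)cc12)S(=O)(=O)c1ccccc1
F13 | step 12 | methyl (2S,6R)-4-[2-(4,5-dimethoxy-7-methylnaphthalen-1-yl)-2-(phenylsulfonyl)acetyl]-2,6-dimethyl-3,6-dihydro-2H-pyridine-1-carboxylate | C[C@H]1N(C(=O)OC)[C@@H](C)CC(=C1)C(=O)C(c1ccc(OC)c2c(OC)cc(C)cc12)S(=O)(=O)c1ccccc1
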